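**Retrosynthetic overview**
1. 22 ⇒ 21 + 12: the C7–C8 bond (alkenyl carbon to the methine on ring A) is made last, by a nickel-catalysed enantioconvergent reductive coupling of alkenyl bromide 21 with the radical from racemic chloride 12; this sets C8.
2. 21 (east, ring B) ⇒ aldehyde 9 + bromo-enone 15: Felkin anti boron aldol (C3, C4), acetylation, Felkin Luche reduction (C5), propanoylation.
3. 12 (west, ring A) ⇒ aldehyde 9: catalyst-matched Felkin ethylation (C3'), then lateral chlorination.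
4. 9 ⇒ chloride 5 + 1-bromo-2-methylprop-1-ene by the same radical nickel coupling (sets the ring-adjacent methine that becomes C2 and C2'), then ozonolysis.
5. Rings: both 4-pyranone rings come from one compound, 3, made in step 1 from pentan-3-one and propanoic acid; no ring is closed later.

Locants: the non-6-ene chain of 22 is C1–C9 (C2 carries ring B, C8 carries ring A); the pentan-2-yl chain on ring A is C1'–C5'.
Ligand: L = 2,2'-(cyclopropane-1,1-diyl)bis(3a,8a-dihydro-8H-indeno[1,2-d]oxazole).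
Assumption: (3aR,3a'R,8aS,8a'S)-L gives the (S) centre at a 1-(pyranyl)ethyl carbon as it does at a 1-arylethyl carbon; if the sense proves opposite, the two antipodes are exchanged between steps 3 and 12.
Assumption: 2-methylpent-1-en-3-one and 1-bromo-2-methylprop-1-ene are purchased.

**Route**

Step 1
Reactants: 1 pentan-3-one; 2 propanoic acid (2 equiv or more)
Product: 3 2,6-diethyl-3,5-dimethyl-4H-pyran-4-one
Conditions: polyphosphoric acid, 120 °C
Reagents that add atoms: none
Why: Polyphosphoric-acid-mediated C-acylation of the ketone at both α-carbons followed by cyclodehydration of the 1,3,5-triketone is the established one-pot route to fully alkylated 4-pyranones, and no stereocentre is formed.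

Step 2
Reactants: 3 2,6-diethyl-3,5-dimethyl-4H-pyran-4-one
Product: 5 2-(1-chloroethyl)-6-ethyl-3,5-dimethyl-4H-pyran-4-one (racemic), via lithium dienolate 4 (not isolated)
Conditions: LiN(SiMe3)2 (0.95 equiv), THF, −78 °C; then cannulated into C2Cl6 (1.5 equiv), THF, −78 °C
Reagents that add atoms: hexachloroethane, ClC(Cl)(Cl)C(Cl)(Cl)Cl
Why: Lateral (vinylogous) deprotonation of a 2-ethyl-4-pyranone gives the extended dienolate, which is chlorinated at the lateral carbon by the positive-chlorine donor (electrophilic halogenation of an extended enolate); inverse addition limits dichlorination, and the racemic centre does not matter because step 3 is stereoconvergent.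

Step 3
Reactants: 5 2-(1-chloroethyl)-6-ethyl-3,5-dimethyl-4H-pyran-4-one; 6 1-bromo-2-methylprop-1-ene
Product: 7 2-ethyl-3,5-dimethyl-6-[(2R)-4-methylpent-3-en-2-yl]-4H-pyran-4-one
Conditions: NiCl2·dme (dme = 1,2-dimethoxyethane, 10 mol %), (3aS,3a'S,8aR,8a'R)-L (11 mol %), Mn powder (3 equiv), NaI (0.5 equiv), N,N-dimethylacetamide, 0 °C
Reagents that add atoms: none
Why: Proposed new method: in this enantioconvergent reductive cross-electrophile coupling the alkenyl bromide adds oxidatively to zerovalent nickel, halogen abstraction from either enantiomer of 5 gives a planar 1-(4-oxopyranyl)ethyl radical (stabilised like a benzylic or vinylogous α-keto radical) that is captured by the chiral bis(oxazoline)–alkenylnickel species, and reductive elimination sets the (R) centre under ligand control with Mn as terminal reductant; the closest known reaction type is the nickel/bis(oxazoline)-catalysed asymmetric reductive coupling of alkenyl bromides with racemic secondary benzylic chlorides.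

Step 4
Reactants: 7 2-ethyl-3,5-dimethyl-6-[(2R)-4-methylpent-3-en-2-yl]-4H-pyran-4-one
Product: 9 (2S)-2-(6-ethyl-3,5-dimethyl-4-oxo-4H-pyran-2-yl)propanal (used crude at once in steps 5 and 8), via secondary ozonide 8 (not isolated)
Conditions: O3, CH2Cl2, −78 °C (Sudan red end point); then PPh3, −78 → 0 °C
Reagents that add atoms: ozone, [O-][O+]=O
Why: Ozonolysis with reductive work-up cleaves the electron-rich trisubstituted alkene much faster than the tetrasubstituted, carbonyl-conjugated ring double bonds, and the cold neutral conditions leave the α-stereocentre intact (same spatial arrangement, descriptor becomes S by priority change).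

Step 5
Reactants: 9 (2S)-2-(6-ethyl-3,5-dimethyl-4-oxo-4H-pyran-2-yl)propanal
Product: 10 2-ethyl-6-[(2R,3S)-3-hydroxypentan-2-yl]-3,5-dimethyl-4H-pyran-4-one
Conditions: Et2Zn (2.5 equiv), (2S)-(−)-3-exo-(dimethylamino)isoborneol (10 mol %), toluene, 0 °C; aq. NH4Cl
Reagents that add atoms: diethylzinc, CC[Zn]CC
Why: Amino-alcohol-catalysed enantioselective addition of diethylzinc to the aldehyde (Si-face delivery) is matched with Felkin–Anh control by the α-pyranyl stereocentre, so C3' is formed as (S), syn to the C2' methyl group.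

Step 6
Reactants: 10 2-ethyl-6-[(2R,3S)-3-hydroxypentan-2-yl]-3,5-dimethyl-4H-pyran-4-one
Product: 12 2-(1-chloroethyl)-6-[(2R,3S)-3-hydroxypentan-2-yl]-3,5-dimethyl-4H-pyran-4-one (both epimers at the C–Cl carbon), via dilithio alkoxide-dienolate 11 (not isolated)
Conditions: LiN(SiMe3)2 (2.1 equiv), THF, −78 °C; C2Cl6 (1.3 equiv), −78 °C; aq. NH4Cl
Reagents that add atoms: hexachloroethane, ClC(Cl)(Cl)C(Cl)(Cl)Cl
Why: The first equivalent of base forms the alkoxide and the second the lateral dienolate of the remaining ethyl group (the methine next to the alkoxide carbon is hindered and electrostatically disfavoured), which is chlorinated as in step 2; C2' and C3' are untouched and the C–Cl epimers converge in step 12.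

Step 7
Reactants: 13 2-methylpent-1-en-3-one
Product: 15 (1E)-1-bromo-2-methylpent-1-en-3-one, via dibromide 14 (not isolated)
Conditions: Br2 (1.0 equiv), CH2Cl2, −78 → 0 °C; then Et3N (1.5 equiv), 0 → 20 °C
Reagents that add atoms: bromine, BrBr
Why: Bromine addition to the enone and amine-induced dehydrobromination of the tertiary α-bromide (bromination–dehydrobromination) gives the conjugated β-bromo enone as the more stable (E) isomer, with bromine trans to the acyl group.

Step 8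
Reactants: 15 (1E)-1-bromo-2-methylpent-1-en-3-one (1.6 equiv); 9 (2S)-2-(6-ethyl-3,5-dimethyl-4-oxo-4H-pyran-2-yl)propanal
Product: 18 2-[(2R,3R,4R,6E)-7-bromo-3-hydroxy-4,6-dimethyl-5-oxohept-6-en-2-yl]-6-ethyl-3,5-dimethyl-4H-pyran-4-one, via enol borinate 16 (not isolated), via boron aldolate 17 (not isolated)
Conditions: 15, (c-C6H11)2BCl (1.8 equiv), Et3N (2.2 equiv), Et2O, −78 → 0 °C; then 9, −78 → −25 °C; MeOH, pH 7 buffer, 30% H2O2, 0 °C
Reagents that add atoms: none
Why: Dicyclohexylboron chloride with triethylamine gives the (E)-enol borinate of the ethyl ketone, whose Zimmerman–Traxler chair gives the anti aldol (C3–OH anti to C4–Me), while Felkin–Anh attack on the α-pyranyl aldehyde sets C3 syn to the C2 methyl group (anti-selective boron aldol reaction).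

Step 9
Reactants: 18 2-[(2R,3R,4R,6E)-7-bromo-3-hydroxy-4,6-dimethyl-5-oxohept-6-en-2-yl]-6-ethyl-3,5-dimethyl-4H-pyran-4-one
Product: 19 (2R,3R,4R,6E)-7-bromo-2-(6-ethyl-3,5-dimethyl-4-oxo-4H-pyran-2-yl)-4,6-dimethyl-5-oxohept-6-en-3-yl acetate
Conditions: Ac2O, pyridine, 4-(dimethylamino)pyridine (cat.), CH2Cl2, 0 °C
Reagents that add atoms: acetic anhydride, CC(=O)OC(C)=O
Why: Nucleophile-catalysed acylation of the secondary alcohol at 0 °C outpaces β-elimination of the β-acetoxy ketone, and no stereocentre is changed.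

Step 10
Reactants: 19 (2R,3R,4R,6E)-7-bromo-2-(6-ethyl-3,5-dimethyl-4-oxo-4H-pyran-2-yl)-4,6-dimethyl-5-oxohept-6-en-3-yl acetate
Product: 20 (2R,3S,4S,5R,6E)-7-bromo-2-(6-ethyl-3,5-dimethyl-4-oxo-4H-pyran-2-yl)-5-hydroxy-4,6-dimethylhept-6-en-3-yl acetate
Conditions: NaBH4, CeCl3·7H2O, MeOH, −78 °C; AcOH quench at −78 °C
Reagents that add atoms: none
Why: Luche reduction gives clean 1,2-reduction of the bromo-enone without touching the esters or the C–Br bond, and Felkin–Anh control by the α-methyl stereocentre (reinforced by the β-acetoxy group) puts the new C5 hydroxyl anti to the C4 methyl and syn to the C3 acetate; the cold acidic quench prevents acetyl migration, and a minor C5 epimer is removed by chromatography.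

Step 11
Reactants: 20 (2R,3S,4S,5R,6E)-7-bromo-2-(6-ethyl-3,5-dimethyl-4-oxo-4H-pyran-2-yl)-5-hydroxy-4,6-dimethylhept-6-en-3-yl acetate
Product: 21 (2R,3S,4R,5R,6E)-3-acetoxy-7-bromo-2-(6-ethyl-3,5-dimethyl-4-oxo-4H-pyran-2-yl)-4,6-dimethylhept-6-en-5-yl propanoate
Conditions: EtCOCl, pyridine, 4-(dimethylamino)pyridine (cat.), CH2Cl2, 0 °C
Reagents that add atoms: propanoyl chloride, CCC(Cl)=O
Why: Standard acylation of the secondary allylic alcohol with an acid chloride is fast enough to prevent 1,3-acyl migration, and no stereocentre is affected.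

Step 12
Reactants: 21 (2R,3S,4R,5R,6E)-3-acetoxy-7-bromo-2-(6-ethyl-3,5-dimethyl-4-oxo-4H-pyran-2-yl)-4,6-dimethylhept-6-en-5-yl propanoate; 12 2-(1-chloroethyl)-6-[(2R,3S)-3-hydroxypentan-2-yl]-3,5-dimethyl-4H-pyran-4-one (1.2 equiv)
Product: 22 (2R,3S,4R,5R,6E,8S)-3-acetoxy-2-(6-ethyl-3,5-dimethyl-4-oxo-4H-pyran-2-yl)-8-{6-[(2R,3S)-3-hydroxypentan-2-yl]-3,5-dimethyl-4-oxo-4H-pyran-2-yl}-4,6-dimethylnon-6-en-5-yl propanoate (CNP0265513.2)
Conditions: NiCl2·dme (15 mol %), (3aR,3a'R,8aS,8a'S)-L (17 mol %), Mn powder (3 equiv), NaI (0.5 equiv), N,N-dimethylacetamide, 0 °C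
Reagents that add atoms: none
Why: Proposed new method: the coupling of step 3 is used to join the two halves, with zerovalent nickel adding oxidatively to the alkenyl bromide of 21 (geometry retained), the planar pyranyl-ethyl radical from either epimer of 12 being captured by the chiral alkenylnickel species, and reductive elimination under control of the enantiomeric ligand setting C8 as (S); the closest known reaction type is the nickel/bis(oxazoline)-catalysed asymmetric reductive coupling of alkenyl bromides with secondary benzylic chlorides, here extended to a 2,2-disubstituted bromoalkene carrying esters and a chloride carrying a free alcohol.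

**Compound list**
1 | pentan-3-one | CCC(=O)CC | starting material
2 | propanoic acid | CCC(=O)O | starting material
3 | 2,6-diethyl-3,5-dimethyl-4H-pyran-4-one | CCc1oc(CC)c(C)c(=O)c1C | intermediate
4 | lithium 6-ethyl-2-ethylidene-3,5-dimethyl-2H-pyran-4-olate (lithium dienolate, not isolated) | [Li+].CC=C1OC(CC)=C(C)C([O-])=C1C | intermediate
5 | 2-(1-chloroethyl)-6-ethyl-3,5-dimethyl-4H-pyran-4-one (racemic) | CCc1oc(C(C)Cl)c(C)c(=O)c1C | intermediate
6 | 1-bromo-2-methylprop-1-ene | CC(C)=CBr | starting material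
7 | 2-ethyl-3,5-dimethyl-6-[(2R)-4-methylpent-3-en-2-yl]-4H-pyran-4-one | CCc1oc([C@H](C)C=C(C)C)c(C)c(=O)c1C | intermediate
8 | 2-[(1S)-1-(5,5-dimethyl-1,2,4-trioxolan-3-yl)ethyl]-6-ethyl-3,5-dimethyl-4H-pyran-4-one (secondary ozonide, trioxolane carbon unassigned, not isolated) | CCc1oc([C@H](C)C2OOC(C)(C)O2)c(C)c(=O)c1C | intermediate
9 | (2S)-2-(6-ethyl-3,5-dimethyl-4-oxo-4H-pyran-2-yl)propanal | CCc1oc([C@H](C)C=O)c(C)c(=O)c1C | intermediate
10 | 2-ethyl-6-[(2R,3S)-3-hydroxypentan-2-yl]-3,5-dimethyl-4H-pyran-4-one | CCc1oc([C@H](C)[C@@H](O)CC)c(C)c(=O)c1C | intermediate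
11 | dilithium 2-ethylidene-3,5-dimethyl-6-[(2R,3S)-3-oxidopentan-2-yl]-2H-pyran-4-olate (not isolated) | [Li+].[Li+].CC=C1OC([C@H](C)[C@@H]([O-])CC)=C(C)C([O-])=C1C | intermediate
12 | 2-(1-chloroethyl)-6-[(2R,3S)-3-hydroxypentan-2-yl]-3,5-dimethyl-4H-pyran-4-one (epimers at the C–Cl carbon) | CC(Cl)c1oc([C@H](C)[C@@H](O)CC)c(C)c(=O)c1C | intermediate
13 | 2-methylpent-1-en-3-one | CCC(=O)C(C)=C | starting material
14 | 1,2-dibromo-2-methylpentan-3-one (not isolated) | CCC(=O)C(C)(Br)CBr | intermediate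
15 | (1E)-1-bromo-2-methylpent-1-en-3-one | CCC(=O)/C(C)=C/Br | intermediate
16 | dicyclohexyl{[(2E,4E)-5-bromo-4-methylpenta-2,4-dien-3-yl]oxy}borane (enol borinate, not isolated) | C/C=C(/OB(C1CCCCC1)C1CCCCC1)\C(C)=C\Br | intermediate
17 | (2R,3R,4R,6E)-7-bromo-2-(6-ethyl-3,5-dimethyl-4-oxo-4H-pyran-2-yl)-4,6-dimethyl-5-oxohept-6-en-3-yl dicyclohexylborinate (boron aldolate, not isolated) | Br/C=C(\C)C(=O)[C@H](C)[C@H](OB(C1CCCCC1)C1CCCCC1)[C@@H](C)c1oc(CC)c(C)c(=O)c1C | intermediate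
18 | 2-[(2R,3R,4R,6E)-7-bromo-3-hydroxy-4,6-dimethyl-5-oxohept-6-en-2-yl]-6-ethyl-3,5-dimethyl-4H-pyran-4-one | Br/C=C(\C)C(=O)[C@H](C)[C@H](O)[C@@H](C)c1oc(CC)c(C)c(=O)c1C | intermediate
19 | (2R,3R,4R,6E)-7-bromo-2-(6-ethyl-3,5-dimethyl-4-oxo-4H-pyran-2-yl)-4,6-dimethyl-5-oxohept-6-en-3-yl acetate | Br/C=C(\C)C(=O)[C@H](C)[C@H](OC(C)=O)[C@@H](C)c1oc(CC)c(C)c(=O)c1C | intermediate
20 | (2R,3S,4S,5R,6E)-7-bromo-2-(6-ethyl-3,5-dimethyl-4-oxo-4H-pyran-2-yl)-5-hydroxy-4,6-dimethylhept-6-en-3-yl acetate | Br/C=C(\C)[C@H](O)[C@H](C)[C@H](OC(C)=O)[C@@H](C)c1oc(CC)c(C)c(=O)c1C | intermediate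
21 | (2R,3S,4R,5R,6E)-3-acetoxy-7-bromo-2-(6-ethyl-3,5-dimethyl-4-oxo-4H-pyran-2-yl)-4,6-dimethylhept-6-en-5-yl propanoate | Br/C=C(\C)[C@H](OC(=O)CC)[C@H](C)[C@H](OC(C)=O)[C@@H](C)c1oc(CC)c(C)c(=O)c1C | intermediate
22 | (2R,3S,4R,5R,6E,8S)-3-acetoxy-2-(6-ethyl-3,5-dimethyl-4-oxo-4H-pyran-2-yl)-8-{6-[(2R,3S)-3-hydroxypentan-2-yl]-3,5-dimethyl-4-oxo-4H-pyran-2-yl}-4,6-dimethylnon-6-en-5-yl propanoate | CCC(=O)O[C@@H](/C(C)=C/[C@H](C)c1oc([C@H](C)[C@@H](O)CC)c(C)c(=O)c1C)[C@H](C)[C@H](OC(C)=O)[C@@H](C)c1oc(CC)c(C)c(=O)c1C | target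

**Step count and risk**

Total step count: 12.
Longest linear sequence: 9 steps (1, 2, 3, 4, 8, 9, 10, 11, 12). The west branch (5, 6) and the bromo-enone (7) are side branches.

Three steps most likely to fail:

Step 12. The risks are ionisation of the allylic propanoate of 21 by zerovalent nickel, slow oxidative addition of the hindered bromoalkene, and interference by the free hydroxyl of 12. The fallback brings the ester in after the coupling and sets out from 12 and 20. Compound 12 is silylated (Et3SiCl, imidazole, CH2Cl2) to 2-(1-chloroethyl)-3,5-dimethyl-6-[(2R,3S)-3-(triethylsilyloxy)pentan-2-yl]-4H-pyran-4-one F1. F1 and the allylic alcohol 20, which has no ionisable allylic ester, are coupled under the catalyst system of step 12 to give (2R,3S,4S,5R,6E,8S)-8-{3,5-dimethyl-4-oxo-6-[(2R,3S)-3-(triethylsilyloxy)pentan-2-yl]-4H-pyran-2-yl}-2-(6-ethyl-3,5-dimethyl-4-oxo-4H-pyran-2-yl)-5-hydroxy-4,6-dimethylnon-6-en-3-yl acetate F2. Propanoylation (EtCOCl, pyridine, 4-(dimethylamino)pyridine) gives (2R,3S,4R,5R,6E,8S)-3-acetoxy-8-{3,5-dimethyl-4-oxo-6-[(2R,3S)-3-(triethylsilyloxy)pentan-2-yl]-4H-pyran-2-yl}-2-(6-ethyl-3,5-dimethyl-4-oxo-4H-pyran-2-yl)-4,6-dimethylnon-6-en-5-yl propanoate F3. HF·pyridine in THF removes the silyl group and the route is rejoined at 22.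

Step 3. This is the first use of a pyranyl-ethyl chloride in the coupling; the risks are low enantioselectivity and elimination to the vinylpyranone. The fallback reaches the aldehyde without a coupling and sets out from 5. DBU in toluene at 60 °C converts 5 into 2-ethenyl-6-ethyl-3,5-dimethyl-4H-pyran-4-one F4. Branched-selective asymmetric hydroformylation of F4 (Rh(acac)(CO)2, the antipode of 1,2-bis(2,5-diphenylphospholano)ethane that gives the (S)-aldehyde, CO/H2, toluene, 60 °C) gives aldehyde 9 directly, where the route is rejoined; steps 3 and 4 are replaced.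

Step 8. The β-bromo enone 15 may not tolerate boron enolisation, and aldehyde 9 can epimerise. The fallback introduces bromine after the aldol and sets out from 13 and 9. Enone 13 is enolised ((c-C6H11)2BCl, Et3N, Et2O) to dicyclohexyl{[(2E)-4-methylpenta-2,4-dien-3-yl]oxy}borane F5. F5 adds to 9 to give the boron aldolate (2R,3R,4R)-2-(6-ethyl-3,5-dimethyl-4-oxo-4H-pyran-2-yl)-4,6-dimethyl-5-oxohept-6-en-3-yl dicyclohexylborinate F6 and, after oxidative work-up, 2-ethyl-6-[(2R,3R,4R)-3-hydroxy-4,6-dimethyl-5-oxohept-6-en-2-yl]-3,5-dimethyl-4H-pyran-4-one F7. Br2 in CH2Cl2 at −78 °C adds to the isopropenyl group to give 2-[(2R,3R,4R)-6,7-dibromo-3-hydroxy-4,6-dimethyl-5-oxoheptan-2-yl]-6-ethyl-3,5-dimethyl-4H-pyran-4-one F8, and Et3N eliminates HBr to give 18, where the route is rejoined.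

Further compounds
F1 | step 12 | 2-(1-chloroethyl)-3,5-dimethyl-6-[(2R,3S)-3-(triethylsilyloxy)pentan-2-yl]-4H-pyran-4-one | CC(Cl)c1oc([C@H](C)[C@@H](O[Si](CC)(CC)CC)CC)c(C)c(=O)c1C
F2 | step 12 | (2R,3S,4S,5R,6E,8S)-8-{3,5-dimethyl-4-oxo-6-[(2R,3S)-3-(triethylsilyloxy)pentan-2-yl]-4H-pyran-2-yl}-2-(6-ethyl-3,5-dimethyl-4-oxo-4H-pyran-2-yl)-5-hydroxy-4,6-dimethylnon-6-en-3-yl acetate | O[C@@H](/C(C)=C/[C@H](C)c1oc([C@H](C)[C@@H](O[Si](CC)(CC)CC)CC)c(C)c(=O)c1C)[C@H](C)[C@H](OC(C)=O)[C@@H](C)c1oc(CC)c(C)c(=O)c1C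
F3 | step 12 | (2R,3S,4R,5R,6E,8S)-3-acetoxy-8-{3,5-dimethyl-4-oxo-6-[(2R,3S)-3-(triethylsilyloxy)pentan-2-yl]-4H-pyran-2-yl}-2-(6-ethyl-3,5-dimethyl-4-oxo-4H-pyran-2-yl)-4,6-dimethylnon-6-en-5-yl propanoate | CCC(=O)O[C@@H](/C(C)=C/[C@H](C)c1oc([C@H](C)[C@@H](O[Si](CC)(CC)CC)CC)c(C)c(=O)c1C)[C@H](C)[C@H](OC(C)=O)[C@@H](C)c1oc(CC)c(C)c(=O)c1C
F4 | step 3 | 2-ethenyl-6-ethyl-3,5-dimethyl-4H-pyran-4-one | C=Cc1oc(CC)c(C)c(=O)c1C
F5 | step 8 | dicyclohexyl{[(2E)-4-methylpenta-2,4-dien-3-yl]oxy}borane | C/C=C(/OB(C1CCCCC1)C1CCCCC1)C(C)=C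
F6 | step 8 | (2R,3R,4R)-2-(6-ethyl-3,5-dimethyl-4-oxo-4H-pyran-2-yl)-4,6-dimethyl-5-oxohept-6-en-3-yl dicyclohexylborinate | C=C(C)C(=O)[C@H](C)[C@H](OB(C1CCCCC1)C1CCCCC1)[C@@H](C)c1oc(CC)c(C)c(=O)c1C
F7 | step 8 | 2-ethyl-6-[(2R,3R,4R)-3-hydroxy-4,6-dimethyl-5-oxohept-6-en-2-yl]-3,5-dimethyl-4H-pyran-4-one | C=C(C)C(=O)[C@H](C)[C@H](O)[C@@H](C)c1oc(CC)c(C)c(=O)c1C
F8 | step 8 | 2-[(2R,3R,4R)-6,7-dibromo-3-hydroxy-4,6-dimethyl-5-oxoheptan-2-yl]-6-ethyl-3,5-dimethyl-4H-pyran-4-one | BrCC(C)(Br)C(=O)[C@H](C)[C@H](O)[C@@H](C)c1oc(CC)c(C)c(=O)c1C
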